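**Retrosynthetic overview**
1. Target 25 ← inversion of the ring carbinol (oxidation, then equatorial hydride delivery) in its C10 epimer 23.
2. 23 ← one epoxide-initiated cation–olefin cascade on the fully functionalised acyclic epoxy triene 22: ring A (C11–C6 bond) forms first, then ring B (C7–C2 bond), and an allylsilane terminator leaves the exocyclic methylene.
3. 22 ← Tsuji–Trost C-allylation of hydroxypyrone 3 with allylic carbonate 18, then O-methylation to the 4-pyranone and formylation of the tertiary alcohol.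
4. 18 ← acetoacetate dianion / enol phosphate / Me3SiCH2MgCl homologation of epoxy bromide 13 ← neryl acetate 4 (SeO2 oxidation, Sharpless epoxidation, triflate alkylation, MeMgCl).
5. 3 ← methyl acetoacetate + malonyl dichloride (polyketide-like pyranone closure).

Assumption: the SMILES is taken literally. It encodes a cis-fused decalin (ring-fusion H and angular CH3 on the same face), so the central olefin of the precursor must be Z (neryl unit).

Locants used below: C1 = CH2 on the pyranone, then C2…C14 along the chain (C14 = CMe2–O). Ring B = C2–C7, ring A = C6–C11. The target is (2S,6R,7S,10S,11R) in these locants.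

Step 1
Reactants: 1 methyl acetoacetate; 2 malonyl dichloride
Product: 3 methyl 4-hydroxy-2-methyl-6-oxo-6H-pyran-3-carboxylate
Conditions: CH2Cl2, 0 °C → reflux (HCl evolves), crystallise
Reagents that add atoms: none
Why: C-acylation of the keto-ester α-carbon and O-acylation of its enol by the bis-acid chloride (Elvidge-type 4-hydroxy-2-pyranone annulation) closes the ring and leaves a single nucleophilic ring CH for the later allylation; no stereocentre.

Step 2
Reactants: 4 neryl acetate [(2Z)-3,7-dimethylocta-2,6-dien-1-yl acetate]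
Product: 5 (2Z,6E)-8-hydroxy-3,7-dimethylocta-2,6-dien-1-yl acetate
Conditions: SeO2 (0.1 equiv), t-BuOOH (3 equiv), salicylic acid (0.1 equiv), CH2Cl2, 23 °C
Reagents that add atoms: tert-butyl hydroperoxide, CC(C)(C)OO (oxygen, relayed by SeO2, O=[Se]=O)
Why: SeO2 allylic oxidation (ene reaction then [2,3]-shift) hydroxylates the E-methyl of the electron-rich distal olefin, while the proximal Z-olefin is deactivated by the allylic acetate and keeps its geometry.

Step 3
Reactants: 5 (2Z,6E)-8-hydroxy-3,7-dimethylocta-2,6-dien-1-yl acetate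
Product: 6 (2Z)-5-[(2R,3R)-3-(hydroxymethyl)-3-methyloxiran-2-yl]-3-methylpent-2-en-1-yl acetate
Conditions: Ti(Oi-Pr)4 (10 mol %), D-(−)-diethyl tartrate (12 mol %), t-BuOOH, 4 Å MS, CH2Cl2, −20 °C
Reagents that add atoms: tert-butyl hydroperoxide, CC(C)(C)OO
Why: Katsuki–Sharpless asymmetric epoxidation is directed by the allylic hydroxyl (only the 10,11-olefin reacts); the D-tartrate sets C10 and C11 as (R,R), and the E-olefin fixes chain and CH2OH trans on the oxirane.

Step 4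
Reactants: 6 (2Z)-5-[(2R,3R)-3-(hydroxymethyl)-3-methyloxiran-2-yl]-3-methylpent-2-en-1-yl acetate
Product: 8 ethyl 3-[(2R,3R)-3-[(3Z)-5-acetoxy-3-methylpent-3-en-1-yl]-2-methyloxiran-2-yl]propanoate, via epoxy triflate 7 (not isolated)
Conditions: Tf2O, 2,6-lutidine, CH2Cl2, −78 °C; then cannulate into LiCH2CO2Et (EtOAc, LiN(i-Pr)2), THF–DMPU, −78 → −30 °C
Reagents that add atoms: ethyl acetate, CCOC(C)=O
Why: SN2 displacement of a primary oxiranylmethyl triflate by an ester enolate forms C12–C13 without touching the epoxide centres (the tied-back oxirane eases the neopentyl-like hindrance), and any acetate lost to the enolate is irrelevant because step 5 removes it.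

Step 5
Reactants: 8 ethyl 3-[(2R,3R)-3-[(3Z)-5-acetoxy-3-methylpent-3-en-1-yl]-2-methyloxiran-2-yl]propanoate
Product: 11 (2Z)-3-methyl-5-[(2R,3R)-3-methyl-3-{3-methyl-3-[(trimethylsilyl)oxy]butyl}oxiran-2-yl]pent-2-en-1-ol, via magnesium dialkoxide of epoxy diol 9 (not isolated), via bis(trimethylsilyl) ether 10 (not isolated)
Conditions: MeMgCl (5 equiv), THF, −20 → 0 °C; then Me3SiCl, 0 → 23 °C; work-up K2CO3, MeOH, 0 °C
Reagents that add atoms: methylmagnesium chloride, C[Mg]Cl; chlorotrimethylsilane, C[Si](C)(C)Cl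
Why: Double Grignard addition turns the ester into the C14 tertiary carbinol and the same reagent cleaves the acetate; silylation in the flask masks the tertiary alkoxide before it can open the neighbouring epoxide to a tetrahydrofuran, and mild methanolysis frees only the primary silyl ether.

Step 6
Reactants: 11 (2Z)-3-methyl-5-[(2R,3R)-3-methyl-3-{3-methyl-3-[(trimethylsilyl)oxy]butyl}oxiran-2-yl]pent-2-en-1-ol
Product: 13 (2R,3R)-3-[(3Z)-5-bromo-3-methylpent-3-en-1-yl]-2-methyl-2-{3-methyl-3-[(trimethylsilyl)oxy]butyl}oxirane, via allylic mesylate 12 (not isolated)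
Conditions: MsCl, Et3N, THF, −40 °C; then LiBr, THF, 0 °C
Reagents that add atoms: lithium bromide, [Li+].[Br-]
Why: Mesylation and direct SN2 bromide displacement at low temperature, the standard route to epoxy-polyprenyl bromides, proceed without allylic transposition and keep the Z-olefin and the epoxide.

Step 7
Reactants: 13 (2R,3R)-3-[(3Z)-5-bromo-3-methylpent-3-en-1-yl]-2-methyl-2-{3-methyl-3-[(trimethylsilyl)oxy]butyl}oxirane; 1 methyl acetoacetate
Product: 14 methyl (6Z)-7-methyl-9-[(2R,3R)-3-methyl-3-{3-methyl-3-[(trimethylsilyl)oxy]butyl}oxiran-2-yl]-3-oxonon-6-enoate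
Conditions: 1, NaH then n-BuLi, THF, 0 °C; then 13, 0 °C; NH4Cl
Reagents that add atoms: none
Why: Huckin–Weiler dianion alkylation occurs only at the terminal (γ) carbon of the acetoacetate dianion, forming C4–C5 by SN2 on the allylic bromide.

Step 8
Reactants: 14 methyl (6Z)-7-methyl-9-[(2R,3R)-3-methyl-3-{3-methyl-3-[(trimethylsilyl)oxy]butyl}oxiran-2-yl]-3-oxonon-6-enoate
Product: 15 methyl (2Z,6Z)-3-[(diethoxyphosphoryl)oxy]-7-methyl-9-[(2R,3R)-3-methyl-3-{3-methyl-3-[(trimethylsilyl)oxy]butyl}oxiran-2-yl]nona-2,6-dienoate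
Conditions: NaH (1.05 equiv), Et2O, 0 °C; then ClP(O)(OEt)2
Reagents that add atoms: diethyl chlorophosphate, CCOP(=O)(Cl)OCC
Why: O-phosphorylation of the chelated sodium enolate of the β-keto ester gives the Z-enol phosphate (P–O cis to the ester), which fixes the geometry of the later allylsilane.

Step 9
Reactants: 15 methyl (2Z,6Z)-3-[(diethoxyphosphoryl)oxy]-7-methyl-9-[(2R,3R)-3-methyl-3-{3-methyl-3-[(trimethylsilyl)oxy]butyl}oxiran-2-yl]nona-2,6-dienoate
Product: 16 methyl (2Z,6Z)-7-methyl-9-[(2R,3R)-3-methyl-3-{3-methyl-3-[(trimethylsilyl)oxy]butyl}oxiran-2-yl]-3-[(trimethylsilyl)methyl]nona-2,6-dienoate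
Conditions: Me3SiCH2MgCl (3 equiv), Ni(acac)2 (5 mol %), THF, 0 → 23 °C
Reagents that add atoms: (trimethylsilyl)methylmagnesium chloride, C[Si](C)(C)C[Mg]Cl
Why: Nickel-catalysed Kumada coupling of the enol phosphate (Weiler allylsilane synthesis) replaces P–O by CH2SiMe3 with retention, so CH2Si ends cis to C1, and the weakly nucleophilic Grignard spares the ester and the epoxide.

Step 10
Reactants: 16 methyl (2Z,6Z)-7-methyl-9-[(2R,3R)-3-methyl-3-{3-methyl-3-[(trimethylsilyl)oxy]butyl}oxiran-2-yl]-3-[(trimethylsilyl)methyl]nona-2,6-dienoate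
Product: 18 methyl (2Z,6Z)-7-methyl-9-[(2R,3R)-3-methyl-3-{3-methyl-3-[(trimethylsilyl)oxy]butyl}oxiran-2-yl]-3-[(trimethylsilyl)methyl]nona-2,6-dien-1-yl carbonate, via allylic alcohol 17 (not isolated)
Conditions: i-Bu2AlH (2.5 equiv), CH2Cl2, −78 °C; then pyridine, DMAP, ClCO2Me, −78 → 0 °C
Reagents that add atoms: methyl chloroformate, COC(=O)Cl
Why: 1,2-Reduction of the enoate by the aluminium hydride and acylation of the resulting aluminium alkoxide in the same flask (as in reductive acetylation) give the allylic carbonate without exposing the acid-sensitive allylsilane alcohol to isolation.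

Step 11
Reactants: 18 methyl (2Z,6Z)-7-methyl-9-[(2R,3R)-3-methyl-3-{3-methyl-3-[(trimethylsilyl)oxy]butyl}oxiran-2-yl]-3-[(trimethylsilyl)methyl]nona-2,6-dien-1-yl carbonate; 3 methyl 4-hydroxy-2-methyl-6-oxo-6H-pyran-3-carboxylate
Product: 19 methyl 4-hydroxy-2-methyl-5-{(2Z,6Z)-7-methyl-9-[(2R,3R)-3-methyl-3-{3-methyl-3-[(trimethylsilyl)oxy]butyl}oxiran-2-yl]-3-[(trimethylsilyl)methyl]nona-2,6-dien-1-yl}-6-oxo-6H-pyran-3-carboxylate
Conditions: 3 (2 equiv), Pd(PPh3)4 (5 mol %), THF, 23 °C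
Reagents that add atoms: none
Why: Tsuji–Trost allylation, in which zerovalent palladium ionises the carbonate, the released methoxide is quenched by the acidic pyrone, and the soft pyronate carbon attacks the unhindered C1 terminus (linear product, olefin geometry kept), C-alkylation at 23 °C being faster than desilylation to a trimethylenemethane complex.

Step 12
Reactants: 19 methyl 4-hydroxy-2-methyl-5-{(2Z,6Z)-7-methyl-9-[(2R,3R)-3-methyl-3-{3-methyl-3-[(trimethylsilyl)oxy]butyl}oxiran-2-yl]-3-[(trimethylsilyl)methyl]nona-2,6-dien-1-yl}-6-oxo-6H-pyran-3-carboxylate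
Product: 20 methyl 6-methoxy-2-methyl-5-{(2Z,6Z)-7-methyl-9-[(2R,3R)-3-methyl-3-{3-methyl-3-[(trimethylsilyl)oxy]butyl}oxiran-2-yl]-3-[(trimethylsilyl)methyl]nona-2,6-dien-1-yl}-4-oxo-4H-pyran-3-carboxylate
Conditions: MeOTf (1.1 equiv), 2,6-di-tert-butyl-4-methylpyridine, CH2Cl2, 0 °C
Reagents that add atoms: methyl trifluoromethanesulfonate, COS(=O)(=O)C(F)(F)F
Why: Beak-type hard O-methylation of the neutral hydroxypyranone occurs at the lactone carbonyl oxygen (the 4-OH is hydrogen-bonded to the ester) and proton loss gives the 2-methoxy-4-pyranone, while the hindered base keeps acid away from epoxide and allylsilane.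

Step 13
Reactants: 20 methyl 6-methoxy-2-methyl-5-{(2Z,6Z)-7-methyl-9-[(2R,3R)-3-methyl-3-{3-methyl-3-[(trimethylsilyl)oxy]butyl}oxiran-2-yl]-3-[(trimethylsilyl)methyl]nona-2,6-dien-1-yl}-4-oxo-4H-pyran-3-carboxylate
Product: 22 methyl 5-{(2Z,6Z)-9-[(2R,3R)-3-[3-(formyloxy)-3-methylbutyl]-3-methyloxiran-2-yl]-7-methyl-3-[(trimethylsilyl)methyl]nona-2,6-dien-1-yl}-6-methoxy-2-methyl-4-oxo-4H-pyran-3-carboxylate, via tertiary alcohol 21 (not isolated)
Conditions: Bu4NF–AcOH (1:1), THF, 0 °C; then AcOCHO, pyridine, DMAP (cat.), 0 → 23 °C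
Reagents that add atoms: acetic formic anhydride, CC(=O)OC=O
Why: Buffered fluoride cleaves only the O–Si bond (the allylic C–Si bond is inert at 0 °C) and the mixed anhydride formylates the tertiary alcohol at once, so the hydroxy epoxide never accumulates and the formate serves as the non-nucleophilic cap needed in step 14.

Step 14
Reactants: 22 methyl 5-{(2Z,6Z)-9-[(2R,3R)-3-[3-(formyloxy)-3-methylbutyl]-3-methyloxiran-2-yl]-7-methyl-3-[(trimethylsilyl)methyl]nona-2,6-dien-1-yl}-6-methoxy-2-methyl-4-oxo-4H-pyran-3-carboxylate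
Product: 23 methyl 5-{[(1S,4aR,5R,6R,8aS)-5-[3-(formyloxy)-3-methylbutyl]-6-hydroxy-5,8a-dimethyl-2-methylidenedecahydronaphthalen-1-yl]methyl}-6-methoxy-2-methyl-4-oxo-4H-pyran-3-carboxylate (cis-fused, C10 epimer of the target)
Conditions: MeAlCl2 (3.5 equiv), CH2Cl2, −78 °C, 30 min; then Et3N, MeOH–H2O
Reagents that add atoms: none
Why: Lewis-acid epoxide-initiated cation–olefin bicyclisation with an allylsilane terminator (Stork–Eschenmoser logic) through a chair–chair array, in which C6 opens the (10R,11R)-epoxide at C11 with inversion (C11 R, C10–O equatorial), anti addition across the 6Z-olefin gives the cis ring fusion with H-6, C7-methyl and C11-methyl on one face, the 2Z allylsilane places C1 equatorial at C2, and anti SE2′ loss of silicon gives only the exocyclic methylene.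

Step 15
Reactants: 23 methyl 5-{[(1S,4aR,5R,6R,8aS)-5-[3-(formyloxy)-3-methylbutyl]-6-hydroxy-5,8a-dimethyl-2-methylidenedecahydronaphthalen-1-yl]methyl}-6-methoxy-2-methyl-4-oxo-4H-pyran-3-carboxylate
Product: 24 methyl 5-{[(1S,4aR,5R,8aS)-5-[3-(formyloxy)-3-methylbutyl]-5,8a-dimethyl-2-methylidene-6-oxodecahydronaphthalen-1-yl]methyl}-6-methoxy-2-methyl-4-oxo-4H-pyran-3-carboxylate
Conditions: Dess–Martin periodinane, NaHCO3, CH2Cl2, 23 °C
Reagents that add atoms: none
Why: Dess–Martin oxidation of the hindered secondary alcohol is neutral and leaves formate, pyranone and exocyclic olefin alone; the ketone has no epimerisable α-stereocentre (C11 is quaternary).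

Step 16
Reactants: 24 methyl 5-{[(1S,4aR,5R,8aS)-5-[3-(formyloxy)-3-methylbutyl]-5,8a-dimethyl-2-methylidene-6-oxodecahydronaphthalen-1-yl]methyl}-6-methoxy-2-methyl-4-oxo-4H-pyran-3-carboxylate
Product: 25 methyl 5-{[(1S,4aR,5R,6S,8aS)-5-[3-(formyloxy)-3-methylbutyl]-6-hydroxy-5,8a-dimethyl-2-methylidenedecahydronaphthalen-1-yl]methyl}-6-methoxy-2-methyl-4-oxo-4H-pyran-3-carboxylate (target)
Conditions: LiBH(s-Bu)3 (1.2 equiv), THF, −78 °C; AcOH quench, neutral work-up
Reagents that add atoms: none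
Why: Selectride-type bulky hydride reduction takes the equatorial trajectory because the axial face of the ring-A ketone is blocked by the syn-axial C5 methylene of the cis-fused ring, giving the axial (10S) alcohol, and at −78 °C the hindered borohydride should spare the formate, the methyl ester and the vinylogous-ester pyranone.

**Compound list**
1 | methyl acetoacetate | CC(=O)CC(=O)OC | starting material
2 | malonyl dichloride | O=C(Cl)CC(=O)Cl | starting material
3 | methyl 4-hydroxy-2-methyl-6-oxo-6H-pyran-3-carboxylate | COC(=O)C1=C(C)OC(=O)C=C1O | intermediate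
4 | neryl acetate, (2Z)-3,7-dimethylocta-2,6-dien-1-yl acetate | CC(=O)OC/C=C(C)\CCC=C(C)C | starting material
5 | (2Z,6E)-8-hydroxy-3,7-dimethylocta-2,6-dien-1-yl acetate | CC(=O)OC/C=C(C)\CC/C=C(C)/CO | intermediate
6 | (2Z)-5-[(2R,3R)-3-(hydroxymethyl)-3-methyloxiran-2-yl]-3-methylpent-2-en-1-yl acetate | CC(=O)OC/C=C(C)\CC[C@H]1O[C@]1(C)CO | intermediate
7 | [(2R,3R)-3-[(3Z)-5-acetoxy-3-methylpent-3-en-1-yl]-2-methyloxiran-2-yl]methyl trifluoromethanesulfonate | CC(=O)OC/C=C(C)\CC[C@H]1O[C@]1(C)COS(=O)(=O)C(F)(F)F | intermediate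
8 | ethyl 3-[(2R,3R)-3-[(3Z)-5-acetoxy-3-methylpent-3-en-1-yl]-2-methyloxiran-2-yl]propanoate | CC(=O)OC/C=C(C)\CC[C@H]1O[C@]1(C)CCC(=O)OCC | intermediate
9 | (2Z)-5-[(2R,3R)-3-(3-hydroxy-3-methylbutyl)-3-methyloxiran-2-yl]-3-methylpent-2-en-1-ol (formed as its magnesium dialkoxide) | OC/C=C(C)\CC[C@H]1O[C@]1(C)CCC(C)(C)O | intermediate
10 | bis(trimethylsilyl) ether of 9 | C[Si](C)(C)OC/C=C(C)\CC[C@H]1O[C@]1(C)CCC(C)(C)O[Si](C)(C)C | intermediate
11 | (2Z)-3-methyl-5-[(2R,3R)-3-methyl-3-{3-methyl-3-[(trimethylsilyl)oxy]butyl}oxiran-2-yl]pent-2-en-1-ol | OC/C=C(C)\CC[C@H]1O[C@]1(C)CCC(C)(C)O[Si](C)(C)C | intermediate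
12 | methanesulfonate of 11 | CS(=O)(=O)OC/C=C(C)\CC[C@H]1O[C@]1(C)CCC(C)(C)O[Si](C)(C)C | intermediate
13 | (2R,3R)-3-[(3Z)-5-bromo-3-methylpent-3-en-1-yl]-2-methyl-2-{3-methyl-3-[(trimethylsilyl)oxy]butyl}oxirane | BrC/C=C(C)\CC[C@H]1O[C@]1(C)CCC(C)(C)O[Si](C)(C)C | intermediate
14 | methyl (6Z)-7-methyl-9-[(2R,3R)-3-methyl-3-{3-methyl-3-[(trimethylsilyl)oxy]butyl}oxiran-2-yl]-3-oxonon-6-enoate | COC(=O)CC(=O)CC/C=C(C)\CC[C@H]1O[C@]1(C)CCC(C)(C)O[Si](C)(C)C | intermediate
15 | methyl (2Z,6Z)-3-[(diethoxyphosphoryl)oxy]-7-methyl-9-[(2R,3R)-3-methyl-3-{3-methyl-3-[(trimethylsilyl)oxy]butyl}oxiran-2-yl]nona-2,6-dienoate | COC(=O)/C=C(\OP(=O)(OCC)OCC)CC/C=C(C)\CC[C@H]1O[C@]1(C)CCC(C)(C)O[Si](C)(C)C | intermediate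
16 | methyl (2Z,6Z)-7-methyl-9-[(2R,3R)-3-methyl-3-{3-methyl-3-[(trimethylsilyl)oxy]butyl}oxiran-2-yl]-3-[(trimethylsilyl)methyl]nona-2,6-dienoate | COC(=O)/C=C(\C[Si](C)(C)C)CC/C=C(C)\CC[C@H]1O[C@]1(C)CCC(C)(C)O[Si](C)(C)C | intermediate
17 | (2Z,6Z)-7-methyl-9-[(2R,3R)-3-methyl-3-{3-methyl-3-[(trimethylsilyl)oxy]butyl}oxiran-2-yl]-3-[(trimethylsilyl)methyl]nona-2,6-dien-1-ol | OC/C=C(\C[Si](C)(C)C)CC/C=C(C)\CC[C@H]1O[C@]1(C)CCC(C)(C)O[Si](C)(C)C | intermediate
18 | methyl carbonate of 17 | COC(=O)OC/C=C(\C[Si](C)(C)C)CC/C=C(C)\CC[C@H]1O[C@]1(C)CCC(C)(C)O[Si](C)(C)C | intermediate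
19 | methyl 4-hydroxy-2-methyl-5-{(2Z,6Z)-7-methyl-9-[(2R,3R)-3-methyl-3-{3-methyl-3-[(trimethylsilyl)oxy]butyl}oxiran-2-yl]-3-[(trimethylsilyl)methyl]nona-2,6-dien-1-yl}-6-oxo-6H-pyran-3-carboxylate | COC(=O)C1=C(C)OC(=O)C(C/C=C(\C[Si](C)(C)C)CC/C=C(C)\CC[C@H]2O[C@]2(C)CCC(C)(C)O[Si](C)(C)C)=C1O | intermediate
20 | methyl 6-methoxy-2-methyl-5-{(2Z,6Z)-7-methyl-9-[(2R,3R)-3-methyl-3-{3-methyl-3-[(trimethylsilyl)oxy]butyl}oxiran-2-yl]-3-[(trimethylsilyl)methyl]nona-2,6-dien-1-yl}-4-oxo-4H-pyran-3-carboxylate | COC(=O)c1c(C)oc(OC)c(C/C=C(\C[Si](C)(C)C)CC/C=C(C)\CC[C@H]2O[C@]2(C)CCC(C)(C)O[Si](C)(C)C)c1=O | intermediate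
21 | tertiary alcohol from 20 (O–SiMe3 replaced by OH) | COC(=O)c1c(C)oc(OC)c(C/C=C(\C[Si](C)(C)C)CC/C=C(C)\CC[C@H]2O[C@]2(C)CCC(C)(C)O)c1=O | intermediate
22 | methyl 5-{(2Z,6Z)-9-[(2R,3R)-3-[3-(formyloxy)-3-methylbutyl]-3-methyloxiran-2-yl]-7-methyl-3-[(trimethylsilyl)methyl]nona-2,6-dien-1-yl}-6-methoxy-2-methyl-4-oxo-4H-pyran-3-carboxylate | COC(=O)c1c(C)oc(OC)c(C/C=C(\C[Si](C)(C)C)CC/C=C(C)\CC[C@H]2O[C@]2(C)CCC(C)(C)OC=O)c1=O | intermediate
23 | methyl 5-{[(1S,4aR,5R,6R,8aS)-5-[3-(formyloxy)-3-methylbutyl]-6-hydroxy-5,8a-dimethyl-2-methylidenedecahydronaphthalen-1-yl]methyl}-6-methoxy-2-methyl-4-oxo-4H-pyran-3-carboxylate | C=C1CC[C@H]2[C@@](C)(CCC(C)(C)OC=O)[C@H](O)CC[C@@]2(C)[C@H]1Cc1c(OC)oc(C)c(C(=O)OC)c1=O | intermediate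
24 | methyl 5-{[(1S,4aR,5R,8aS)-5-[3-(formyloxy)-3-methylbutyl]-5,8a-dimethyl-2-methylidene-6-oxodecahydronaphthalen-1-yl]methyl}-6-methoxy-2-methyl-4-oxo-4H-pyran-3-carboxylate | C=C1CC[C@H]2[C@@](C)(CCC(C)(C)OC=O)C(=O)CC[C@@]2(C)[C@H]1Cc1c(OC)oc(C)c(C(=O)OC)c1=O | intermediate
25 | methyl 5-{[(1S,4aR,5R,6S,8aS)-5-[3-(formyloxy)-3-methylbutyl]-6-hydroxy-5,8a-dimethyl-2-methylidenedecahydronaphthalen-1-yl]methyl}-6-methoxy-2-methyl-4-oxo-4H-pyran-3-carboxylate | C=C1CC[C@H]2[C@@](C)(CCC(C)(C)OC=O)[C@@H](O)CC[C@@]2(C)[C@H]1Cc1c(OC)oc(C)c(C(=O)OC)c1=O | target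

**Totals**
Total step count: 16. Longest linear sequence: 15 steps (steps 2–16 from neryl acetate); step 1 is the one-step side branch.

**Steps most likely to fail and fallbacks**

Step 14 (bicyclisation with the pyranone in place). The Lewis acid may be held by the pyranone, the Z-olefin closes more slowly than an E-olefin, and the allylsilane can be lost by protodesilylation. The fallback leaves the route at 16 and returns at 24: cyclise before the heterocycle is attached. Ester 16 is reduced with i-Bu2AlH to alcohol 17, isolated this time, and silylated (t-BuPh2SiCl, imidazole) to the silyl ether F3. K2CO3 in MeOH removes only the tertiary O–SiMe3 group to give the tertiary alcohol F4, and AcOCHO/pyridine gives the formate F5. MeAlCl2 in CH2Cl2 at −78 °C then gives, by the same chair–chair cascade, the cis-decalin silyl ether F6. HF·pyridine frees the diol F7, Dess–Martin periodinane oxidises both hydroxyls to the keto aldehyde F8, and reductive Knoevenagel alkylation of pyrone 3 (Hantzsch ester, L-proline, CH2Cl2) gives the hydroxypyranone ketone F9. MeOTf with 2,6-di-tert-butyl-4-methylpyridine converts F9 into 24.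

Step 4 (enolate displacement of a triflate beside a fully substituted oxirane carbon). The fallback leaves at 5 and returns at 8, one step longer: alkylate first at the allylic stage and epoxidise afterwards. CBr4/PPh3 converts 5 into the allylic bromide F1, and LiCH2CO2Et (THF, −78 °C) gives the diene ester F2. Shi epoxidation (D-fructose-derived ketone, KHSO5, K2CO3 buffer, MeCN–dimethoxymethane–H2O, 0 °C) attacks only the distal olefin, because the proximal one is deactivated by the allylic acetate, and gives the same (2R,3R)-epoxy ester 8.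

Step 16 (hindered ketone reduced in the presence of a formate). The fallback leaves at 24 and returns at 25: give up the formate and reinstall it. Excess LiBH(s-Bu)3 (−78 → 0 °C) gives the diol F10 with the same axial C10 alcohol. Et3SiCl/imidazole in DMF silylates only the secondary hydroxyl to give the silyl ether F11, AcOCHO with DMAP formylates the remaining tertiary hydroxyl to give F12, and HF·pyridine removes the triethylsilyl group to give 25.

**Further compounds**
F1 | step 4 | (2Z,6E)-8-bromo-3,7-dimethylocta-2,6-dien-1-yl acetate | CC(=O)OC/C=C(C)\CC/C=C(C)/CBr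
F2 | step 4 | ethyl (4E,8Z)-10-acetoxy-4,8-dimethyldeca-4,8-dienoate | CC(=O)OC/C=C(C)\CC/C=C(C)/CCC(=O)OCC
F3 | step 14 | tert-butyldiphenylsilyl ether of allylic alcohol 17 | CC(C)(C)[Si](OC/C=C(\C[Si](C)(C)C)CC/C=C(C)\CC[C@H]1O[C@]1(C)CCC(C)(C)O[Si](C)(C)C)(c1ccccc1)c1ccccc1
F4 | step 14 | tertiary alcohol from F3 (O–SiMe3 replaced by OH) | CC(C)(C)[Si](OC/C=C(\C[Si](C)(C)C)CC/C=C(C)\CC[C@H]1O[C@]1(C)CCC(C)(C)O)(c1ccccc1)c1ccccc1
F5 | step 14 | tertiary formate of F4 | CC(C)(C)[Si](OC/C=C(\C[Si](C)(C)C)CC/C=C(C)\CC[C@H]1O[C@]1(C)CCC(C)(C)OC=O)(c1ccccc1)c1ccccc1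
F6 | step 14 | 4-[(1R,2R,4aS,5S,8aR)-5-{[(tert-butyldiphenylsilyl)oxy]methyl}-2-hydroxy-1,4a-dimethyl-6-methylidenedecahydronaphthalen-1-yl]-2-methylbutan-2-yl formate | C=C1CC[C@H]2[C@@](C)(CCC(C)(C)OC=O)[C@H](O)CC[C@@]2(C)[C@H]1CO[Si](c1ccccc1)(c1ccccc1)C(C)(C)C
F7 | step 14 | diol from F6 (silyl ether replaced by CH2OH) | C=C1CC[C@H]2[C@@](C)(CCC(C)(C)OC=O)[C@H](O)CC[C@@]2(C)[C@H]1CO
F8 | step 14 | keto aldehyde from F7 (ring ketone at C10, CHO at C1) | C=C1CC[C@H]2[C@@](C)(CCC(C)(C)OC=O)C(=O)CC[C@@]2(C)[C@H]1C=O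
F9 | step 14 | 4-hydroxy-2-pyranone analogue of 24 (before O-methylation) | C=C1CC[C@H]2[C@@](C)(CCC(C)(C)OC=O)C(=O)CC[C@@]2(C)[C@H]1CC1=C(O)C(C(=O)OC)=C(C)OC1=O
F10 | step 16 | deformylated target (C10 and C14 diol) | C=C1CC[C@H]2[C@@](C)(CCC(C)(C)O)[C@@H](O)CC[C@@]2(C)[C@H]1Cc1c(OC)oc(C)c(C(=O)OC)c1=O
F11 | step 16 | C10 triethylsilyl ether of F10 | C=C1CC[C@H]2[C@@](C)(CCC(C)(C)O)[C@@H](O[Si](CC)(CC)CC)CC[C@@]2(C)[C@H]1Cc1c(OC)oc(C)c(C(=O)OC)c1=O
F12 | step 16 | C10 triethylsilyl ether of the target | C=C1CC[C@H]2[C@@](C)(CCC(C)(C)OC=O)[C@@H](O[Si](CC)(CC)CC)CC[C@@]2(C)[C@H]1Cc1c(OC)oc(C)c(C(=O)OC)c1=O
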